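The numbers in the tables were computed for substances that don't exist, noise included.

**One point.** One percentage point of the free monomer charged, at c(free monomer) = 0.80 M, was 8.00 mM, half of the 16 mM of initiator charged. So, if each initiator began one chain, each point of monomer in chains added half a unit to the average chain.

- Sunday's: free monomer 0.80 M; initiator 16 mM; the very flask that is asked about, followed so far
- flask: free monomer 0.80 M; initiator 16 mM; time 2.5 min

Sunday's run (percent of the free monomer charged)

| time / s | monomer in chains / % | free monomer / % |
|---|---|---|
| 10.0 | 5.3 | 90.0 |
| 12.0 | 5.8 | 89.0 |
| 20.0 | 4.4 | 85.1 |
| 30.0 | 5.1 | 80.7 |

(standard deviation of a reading: 1 percentage point)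

- the average divides the monomer in chains by the number of chains begun, living and dead together
- the earlier runs were read with a standard deviation of 1 percentage point
- what may be going on: free monomer + initiator -> living end + monomer in chains; monomer in chains + living end -> free monomer + living end; free monomer + living end -> monomer in chains + living end; free monomer -> uncatalysed product; 2 living end -> dead end
- the earlier runs do not show the number of chains; that part of a forecast is a guess

1. average number of monomer units in a chain (chains begun, living or dead) at 2.5 min
2. part of the free monomer that has reacted at 2.5 min

**What stood still.** Sunday's run was this same flask, read early, and the asked flask differed from it in the time of reading, 2.5 min. Between 10.0 s and 30.0 s Sunday's free monomer fell by 9.3 percentage points, while the first and last readings of monomer in chains differed by 0.2 points, less than the 1 point of a reading. I therefore froze monomer in chains at the mean of Sunday's readings, 5.15%, which gave 0.0412 M, the held chain monomer. I took initiator as the limiting reagent, with its whole charge begun as chains, though that was a guess. Dividing gave 2.58 units per chain, which I carried unchanged to the asked time.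

**The forecast.** It gave 1.8 units (1.2 to 4), fewer than my figure, and 58% reacted (53% to 63%), holding that “Chains begun cannot exceed the initiator”.

**The result.** The flask gave 2.75 units and 53.9% reacted.

    free monomer + initiator → living end + monomer in chains (k = 2.51 M⁻¹ s⁻¹)
    monomer in chains + living end → free monomer + living end, rate k2*[living end] as long as [monomer in chains] is above zero (k = 3.41 s⁻¹)
    free monomer + living end → monomer in chains + living end, rate k3*[living end]*[free monomer] (k = 6.58 M⁻¹ s⁻¹)
    free monomer → uncatalysed product (k = 0.00479 s⁻¹)
    2 living end → dead end (k = 179 M⁻¹ s⁻¹)

At 2.50 min the flask held 5.49% as monomer in chains and 0% of its initiator, and the held chain monomer over the initiator charge still gave 2.58 against 2.75. The neighbouring flask, the same charge read at 40 s, takes the same reckoning, again 2.58. It gave 2.75 units, with 5.51% as monomer in chains and 77.9% still free monomer.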